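**Retrosynthetic overview**

1. The target is read as catechin-(4α→8)-catechin-(4α→8)-catechin-(4α→8)-catechin. After global deprotection, the two bonds at C4 of the second unit are cut together: C4–C4a (ring C of the second unit) and C4–C8 (to the third unit). This gives aldehyde 17 and dimer 6.
2. Enabling feature: C4 of the second unit is a diarylmethine CH bonded to C4a of its own ring A and to C8 of ring A of the third unit, both 1,3,5-trioxygenated arenes. It is therefore an aldehyde carbon arylated twice, first within the molecule (closing the pyran ring O1–C2–C3–C4–C4a–C8a), then by the lower dimer.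
3. Aldehyde 17 comes from phenol 8 and epoxy alcohol 12. O1–C2 is made by SN2 opening of a Sharpless epoxide derived from caffeic acid (ring B and C2–C3–C4 of the second unit). Ring A of the second unit is 3,5-bis(benzyloxy)phenol, C-alkylated ortho to its OH by the catechin C4 cation, so the 4→8 regiochemistry of the upper interflavan bond is fixed by construction.
4. Dimer 6 (third and bottom units) and the top unit come from (+)-catechin through the 4-(2-ethoxyethoxy) electrophile 4.
5. Ring order: the rings of the top, third and bottom units come intact from catechin, rings A and B of the second unit are bought as arenes, and ring C of the second unit is closed last (step 14).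

Key step: step 14

Remark: every unit is (2R,3S) and every interflavan bond is 3,4-trans (4α). The flavan units are called top, second, third and bottom unit; in each, ring A is the benzo ring, ring C the pyran ring and ring B the catechol ring, with flavan numbering. Bn = benzyl, Ac = acetyl, TBS = tert-butyldimethylsilyl. 3,5-Bis(benzyloxy)phenol 7 is taken as a commercial phenol.

**Route**

Step 1
Reactants: 1 (+)-catechin
Product: 2 5,7,3',4'-tetra-O-benzyl-(+)-catechin
Conditions: BnBr (4.4 equiv), K2CO3, DMF, 0 °C → rt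
Reagents that add atoms: benzyl bromide BrCc1ccccc1
Why: Williamson ether synthesis; the four phenols are alkylated under carbonate base while the secondary C3 alcohol stays free and no stereocentre is touched.

Step 2
Reactants: 2 5,7,3',4'-tetra-O-benzyl-(+)-catechin
Product: 3 5,7,3',4'-tetra-O-benzyl-4β-(2-ethoxyethoxy)catechin
Conditions: DDQ (2 equiv), 2-ethoxyethanol (5 equiv), CH2Cl2, rt
Reagents that add atoms: 2-ethoxyethanol CCOCCO
Why: DDQ benzylic oxidation (hydride abstraction at the doubly oxygen-activated C4, capture of the cation by the alcohol); quasi-axial entry on the β face should give the 4β ether, and this C4 configuration is erased on later ionisation.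

Step 3
Reactants: 3 5,7,3',4'-tetra-O-benzyl-4β-(2-ethoxyethoxy)catechin
Product: 4 3-O-acetyl-5,7,3',4'-tetra-O-benzyl-4β-(2-ethoxyethoxy)catechin
Conditions: Ac2O, DMAP (cat.), pyridine, rt
Reagents that add atoms: acetic anhydride CC(=O)OC(C)=O
Why: DMAP-catalysed acylation of the only free hydroxyl; the 3-acetoxy group later shields the β face of the C4 cation.

Step 4
Reactants: 4 3-O-acetyl-5,7,3',4'-tetra-O-benzyl-4β-(2-ethoxyethoxy)catechin; 2 5,7,3',4'-tetra-O-benzyl-(+)-catechin (4 equiv)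
Product: 5 3-O-acetyl-octa-O-benzyl-catechin-(4α→8)-catechin
Conditions: Me3SiOTf (0.2 equiv), CH2Cl2, −78 °C; excess 2 recovered
Reagents that add atoms: none
Why: Friedel–Crafts-type interflavan condensation: Me3SiOTf ionises the 4-alkoxy group, and C8 of 2 attacks the C4 cation on the α face, anti to the participating 3-acetoxy group, which sets the new C4 centre 3,4-trans.

Step 5
Reactants: 5 3-O-acetyl-octa-O-benzyl-catechin-(4α→8)-catechin
Product: 6 3,3''-di-O-acetyl-octa-O-benzyl-catechin-(4α→8)-catechin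
Conditions: Ac2O, DMAP (cat.), pyridine, rt
Reagents that add atoms: acetic anhydride CC(=O)OC(C)=O
Why: DMAP-catalysed acylation of the remaining secondary alcohol, so that the nucleophile of the key step carries no free hydroxyl that would consume the silyl triflate.

Step 6
Reactants: 4 3-O-acetyl-5,7,3',4'-tetra-O-benzyl-4β-(2-ethoxyethoxy)catechin; 7 3,5-bis(benzyloxy)phenol (3 equiv)
Product: 8 3-O-acetyl-5,7,3',4'-tetra-O-benzyl-4α-[2,4-bis(benzyloxy)-6-hydroxyphenyl]catechin
Conditions: Me3SiOTf (0.2 equiv), CH2Cl2, −78 → −20 °C; excess 7 recovered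
Reagents that add atoms: none
Why: Friedel–Crafts alkylation of the phenol by the C4 cation at the carbon ortho to the free OH (smallest flanking group; any O-alkylated adduct re-ionises and returns to carbon), with α attack anti to the 3-acetoxy group setting C4 3,4-trans.

Step 7
Reactants: 9 caffeic acid
Product: 10 benzyl (E)-3-[3,4-bis(benzyloxy)phenyl]prop-2-enoate
Conditions: BnBr (3.5 equiv), K2CO3, DMF, 60 °C
Reagents that add atoms: benzyl bromide BrCc1ccccc1
Why: Williamson etherification of both phenols and carboxylate O-alkylation in one operation; the E alkene is untouched.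

Step 8
Reactants: 10 benzyl (E)-3-[3,4-bis(benzyloxy)phenyl]prop-2-enoate
Product: 11 (E)-3-[3,4-bis(benzyloxy)phenyl]prop-2-en-1-ol
Conditions: iBu2AlH (2.5 equiv), CH2Cl2, −78 °C; Rochelle salt work-up
Reagents that add atoms: none
Why: 1,2-reduction of the α,β-unsaturated ester by diisobutylaluminium hydride gives the E allylic alcohol without touching the alkene.

Step 9
Reactants: 11 (E)-3-[3,4-bis(benzyloxy)phenyl]prop-2-en-1-ol
Product: 12 [(2S,3S)-3-[3,4-bis(benzyloxy)phenyl]oxiran-2-yl]methanol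
Conditions: Ti(OiPr)4 (10 mol%), L-(+)-diisopropyl tartrate (12 mol%), tBuOOH (2 equiv), 4 Å molecular sieves, CH2Cl2, −20 °C; non-acidic work-up, Et3N-deactivated silica
Reagents that add atoms: tert-butyl hydroperoxide CC(C)(C)OO
Why: Sharpless asymmetric epoxidation; the L-(+)-tartrate catalyst delivers oxygen to the face of the E allylic alcohol that gives the (2S,3S) trans epoxide, which fixes the future C3 and, after inversion, the future C2 of the second unit.

Step 10
Reactants: 8 3-O-acetyl-5,7,3',4'-tetra-O-benzyl-4α-[2,4-bis(benzyloxy)-6-hydroxyphenyl]catechin; 12 [(2S,3S)-3-[3,4-bis(benzyloxy)phenyl]oxiran-2-yl]methanol (1.5 equiv)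
Product: 13 (2S,3R)-3-aryloxy-3-[3,4-bis(benzyloxy)phenyl]propane-1,2-diol (aryloxy = phenol oxygen of 8)
Conditions: Cs2CO3 (0.3 equiv), DMF, 65 °C
Reagents that add atoms: none
Why: SN2 opening of the 3-arylglycidol by the phenoxide at the benzylic carbon (the known regiochemistry for phenols and 3-arylglycidols under base) with inversion gives the R benzylic ether (future C2) and leaves the S carbinol (future C3), i.e. the 2,3-trans relationship of catechin.

Step 11
Reactants: 13 (2S,3R)-3-aryloxy-3-[3,4-bis(benzyloxy)phenyl]propane-1,2-diol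
Product: 15 2-O-acetyl-1-O-TBS derivative of 13, via silyl ether 14 (not isolated)
Conditions: TBSCl (1.1 equiv), Et3N, DMAP (cat.), CH2Cl2, 0 °C; then Ac2O, rt
Reagents that add atoms: tert-butyldimethylsilyl chloride CC(C)(C)[Si](C)(C)Cl; acetic anhydride CC(=O)OC(C)=O
Why: selective silylation of the primary hydroxyl followed by DMAP-catalysed acylation of the secondary one in the same flask differentiates the two hydroxyls without touching a stereocentre.

Step 12
Reactants: 15 2-O-acetyl-1-O-TBS derivative of 13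
Product: 16 (2S,3R)-2-acetoxy-3-aryloxy-3-[3,4-bis(benzyloxy)phenyl]propan-1-ol
Conditions: HF·pyridine, pyridine/THF, 0 °C → rt
Reagents that add atoms: none
Why: fluoride desilylation under weakly acidic conditions frees the primary alcohol without the base-induced acetyl migration from the secondary to the primary oxygen.

Step 13
Reactants: 16 (2S,3R)-2-acetoxy-3-aryloxy-3-[3,4-bis(benzyloxy)phenyl]propan-1-ol
Product: 17 (2R,3R)-2-acetoxy-3-aryloxy-3-[3,4-bis(benzyloxy)phenyl]propanal
Conditions: Dess–Martin periodinane (1.3 equiv), NaHCO3 (3 equiv), CH2Cl2, 0 °C; crude 17 used at once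
Reagents that add atoms: none
Why: Dess–Martin oxidation is non-basic, so the α-acetoxy β-aryloxy aldehyde should form without epimerisation at the α carbon or β-elimination of the aryloxide.

Step 14
Reactants: 17 (2R,3R)-2-acetoxy-3-aryloxy-3-[3,4-bis(benzyloxy)phenyl]propanal; 6 3,3''-di-O-acetyl-octa-O-benzyl-catechin-(4α→8)-catechin (3 equiv)
Product: 20 tetra-O-acetyl-hexadeca-O-benzyl catechin tetramer, via 4-silyloxyflavan 18 (not isolated), via flavan-4-yl cation 19 (not isolated)
Conditions: Me3SiOTf (2.3 equiv), 2,6-di-tert-butyl-4-methylpyridine (2.5 equiv), CH2Cl2, −78 → −40 °C; excess 6 recovered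
Reagents that add atoms: none
Why: Proposed new method: Me3SiOTf silylates the aldehyde oxygen of 17, and C4a of the tethered 1,3,5-trioxygenated ring A (the only free position ortho to the ether oxygen, the other carrying the top unit) attacks the carbonyl carbon in a 6-exo-trig Friedel–Crafts hydroxyalkylation that closes ring C of the second unit as 4-silyloxyflavan 18. A second equivalent of Me3SiOTf ionises the doubly donor-activated C4–O bond of 18 to cation 19, which C8 of the upper unit of 6 captures in an intermolecular Friedel–Crafts alkylation, so both C–C bonds at C4, the last ring and the union of the two dimeric halves arise from one aldehyde carbon. The closest known reaction types are the Me3SiOTf-promoted condensation of 3-O-acetyl-4-alkoxyflavans with flavan-3-ol nucleophiles (steps 4 and 6), the Lewis acid cyclisation of 3-aryloxypropanals to chroman-4-ols and the twofold arylation of aldehydes to triarylmethanes; their merger on an acyclic aryl ether aldehyde is what is new. The only new stereocentre, C4 of the second unit, is set at cation 19: the half-chair keeps the C2 aryl group equatorial and the 3-acetoxy group closes the β face by acetoxonium participation and bulk, so the nucleophile enters on the α face, trans to C3–O (4α→8), while C2 and C3 come unchanged from 17. Chemoselectivity rests on ring A being far more nucleophilic than catechol ring B (which would give an indanol) and on the hindered pyridine removing triflic acid, so that the benzylic C2–O1 ether and the existing interflavan bonds are not ionised. Site selectivity for C8 of the upper unit of 6 follows the known preference of dimeric flavan nucleophiles for that position, and the excess of 6 suppresses capture of 19 by the free C6 and C8 of the top unit.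

Step 15
Reactants: 20 tetra-O-acetyl-hexadeca-O-benzyl catechin tetramer
Product: 21 hexadeca-O-benzyl catechin-(4α→8)-catechin-(4α→8)-catechin-(4α→8)-catechin
Conditions: NaOMe (0.5 equiv), MeOH/THF (1:1), 40 °C
Reagents that add atoms: none
Why: Zemplén transesterification removes the four secondary acetates; with all phenols benzylated there is no base-sensitive quinone methide pathway and no stereocentre is at risk.

Step 16
Reactants: 21 hexadeca-O-benzyl catechin-(4α→8)-catechin-(4α→8)-catechin-(4α→8)-catechin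
Product: 22 catechin-(4α→8)-catechin-(4α→8)-catechin-(4α→8)-catechin (target)
Conditions: H2 (1 atm), Pd(OH)2/C, THF/MeOH/H2O, rt; filtration, lyophilisation
Reagents that add atoms: none
Why: catalytic hydrogenolysis cleaves the sixteen benzyl aryl ethers under neutral conditions that leave the interflavan bonds, the benzylic C2–O1 ethers and all stereocentres intact.

**Compound list**

1 | (+)-catechin, (2R,3S)-2-(3,4-dihydroxyphenyl)chromane-3,5,7-triol | Oc1cc(O)c2c(c1)O[C@H](c1ccc(O)c(O)c1)[C@@H](O)C2 | starting material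
2 | 5,7,3',4'-tetra-O-benzyl-(+)-catechin | c1(OCc3ccccc3)cc(OCc3ccccc3)c2c(c1)O[C@H](c1ccc(OCc3ccccc3)c(OCc3ccccc3)c1)[C@@H](O)C2 | intermediate
3 | (2R,3S,4S)-5,7,3',4'-tetra-O-benzyl-4β-(2-ethoxyethoxy)catechin (4-alkoxy cis to 3-OH) | c1(OCc3ccccc3)cc(OCc3ccccc3)c2c(c1)O[C@H](c1ccc(OCc3ccccc3)c(OCc3ccccc3)c1)[C@@H](O)[C@H]2OCCOCC | intermediate
4 | 3-O-acetyl derivative of 3 | c1(OCc3ccccc3)cc(OCc3ccccc3)c2c(c1)O[C@H](c1ccc(OCc3ccccc3)c(OCc3ccccc3)c1)[C@@H](OC(C)=O)[C@H]2OCCOCC | intermediate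
5 | 3-O-acetyl-5,7,3',4'-tetra-O-benzylcatechin-(4α→8)-5,7,3',4'-tetra-O-benzylcatechin | c1(OCc3ccccc3)cc(OCc3ccccc3)c2c(c1)O[C@H](c1ccc(OCc3ccccc3)c(OCc3ccccc3)c1)[C@@H](OC(C)=O)[C@@H]2c1c(OCc3ccccc3)cc(OCc3ccccc3)c2c1O[C@H](c1ccc(OCc3ccccc3)c(OCc3ccccc3)c1)[C@@H](O)C2 | intermediate
6 | 3-O-acetyl derivative of 5 at the lower unit (both 3-hydroxyls acetylated) | c1(OCc3ccccc3)cc(OCc3ccccc3)c2c(c1)O[C@H](c1ccc(OCc3ccccc3)c(OCc3ccccc3)c1)[C@@H](OC(C)=O)[C@@H]2c1c(OCc3ccccc3)cc(OCc3ccccc3)c2c1O[C@H](c1ccc(OCc3ccccc3)c(OCc3ccccc3)c1)[C@@H](OC(C)=O)C2 | intermediate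
7 | 3,5-bis(benzyloxy)phenol | Oc1cc(OCc2ccccc2)cc(OCc2ccccc2)c1 | starting material
8 | 3-O-acetyl-5,7,3',4'-tetra-O-benzyl-4α-[2,4-bis(benzyloxy)-6-hydroxyphenyl]catechin (2,3-trans-3,4-trans) | c1(OCc3ccccc3)cc(OCc3ccccc3)c2c(c1)O[C@H](c1ccc(OCc3ccccc3)c(OCc3ccccc3)c1)[C@@H](OC(C)=O)[C@@H]2c1c(O)cc(OCc3ccccc3)cc1OCc3ccccc3 | intermediate
9 | caffeic acid, (E)-3-(3,4-dihydroxyphenyl)prop-2-enoic acid | OC(=O)/C=C/c1ccc(O)c(O)c1 | starting material
10 | benzyl (E)-3-[3,4-bis(benzyloxy)phenyl]prop-2-enoate | O=C(OCc1ccccc1)/C=C/c1ccc(OCc2ccccc2)c(OCc2ccccc2)c1 | intermediate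
11 | (E)-3-[3,4-bis(benzyloxy)phenyl]prop-2-en-1-ol | OC/C=C/c1ccc(OCc2ccccc2)c(OCc2ccccc2)c1 | intermediate
12 | [(2S,3S)-3-[3,4-bis(benzyloxy)phenyl]oxiran-2-yl]methanol (trans epoxide) | OC[C@@H]1O[C@H]1c1ccc(OCc2ccccc2)c(OCc2ccccc2)c1 | intermediate
13 | (2S,3R)-3-[3,4-bis(benzyloxy)phenyl]-3-aryloxypropane-1,2-diol, the aryl group being the 3,5-bis(benzyloxy)phenyl ring of 8 that carries the top unit at its 2-position | c1(OCc3ccccc3)cc(OCc3ccccc3)c2c(c1)O[C@H](c1ccc(OCc3ccccc3)c(OCc3ccccc3)c1)[C@@H](OC(C)=O)[C@@H]2c1c(O[C@H](c4ccc(OCc3ccccc3)c(OCc3ccccc3)c4)[C@@H](O)CO)cc(OCc3ccccc3)cc1OCc3ccccc3 | intermediate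
14 | 1-O-tert-butyldimethylsilyl ether of 13 | c1(OCc3ccccc3)cc(OCc3ccccc3)c2c(c1)O[C@H](c1ccc(OCc3ccccc3)c(OCc3ccccc3)c1)[C@@H](OC(C)=O)[C@@H]2c1c(O[C@H](c4ccc(OCc3ccccc3)c(OCc3ccccc3)c4)[C@@H](O)CO[Si](C)(C)C(C)(C)C)cc(OCc3ccccc3)cc1OCc3ccccc3 | intermediate
15 | 2-O-acetyl-1-O-tert-butyldimethylsilyl derivative of 13 | c1(OCc3ccccc3)cc(OCc3ccccc3)c2c(c1)O[C@H](c1ccc(OCc3ccccc3)c(OCc3ccccc3)c1)[C@@H](OC(C)=O)[C@@H]2c1c(O[C@H](c4ccc(OCc3ccccc3)c(OCc3ccccc3)c4)[C@@H](OC(C)=O)CO[Si](C)(C)C(C)(C)C)cc(OCc3ccccc3)cc1OCc3ccccc3 | intermediate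
16 | (2S,3R)-2-acetoxy-3-aryloxy-3-[3,4-bis(benzyloxy)phenyl]propan-1-ol (aryl as in 13) | c1(OCc3ccccc3)cc(OCc3ccccc3)c2c(c1)O[C@H](c1ccc(OCc3ccccc3)c(OCc3ccccc3)c1)[C@@H](OC(C)=O)[C@@H]2c1c(O[C@H](c4ccc(OCc3ccccc3)c(OCc3ccccc3)c4)[C@@H](OC(C)=O)CO)cc(OCc3ccccc3)cc1OCc3ccccc3 | intermediate
17 | (2R,3R)-2-acetoxy-3-aryloxy-3-[3,4-bis(benzyloxy)phenyl]propanal (aryl as in 13; same spatial arrangement as 16) | c1(OCc3ccccc3)cc(OCc3ccccc3)c2c(c1)O[C@H](c1ccc(OCc3ccccc3)c(OCc3ccccc3)c1)[C@@H](OC(C)=O)[C@@H]2c1c(O[C@H](c4ccc(OCc3ccccc3)c(OCc3ccccc3)c4)[C@@H](OC(C)=O)C=O)cc(OCc3ccccc3)cc1OCc3ccccc3 | intermediate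
18 | ring-closed dimer: 3-O-acetyl-tetra-O-benzylcatechin-(4α→8)-3-O-acetyl-tetra-O-benzyl-4-(trimethylsilyloxy)catechin (C4 of the silyl ether drawn 3,4-trans; immaterial) | c1(OCc3ccccc3)cc(OCc3ccccc3)c2c(c1)O[C@H](c1ccc(OCc3ccccc3)c(OCc3ccccc3)c1)[C@@H](OC(C)=O)[C@@H]2c1c(OCc3ccccc3)cc(OCc3ccccc3)c2c1O[C@H](c1ccc(OCc3ccccc3)c(OCc3ccccc3)c1)[C@@H](OC(C)=O)[C@@H]2O[Si](C)(C)C | intermediate
19 | C4 cation of the second unit of 18, as its triflate ion pair | c1(OCc3ccccc3)cc(OCc3ccccc3)c2c(c1)O[C@H](c1ccc(OCc3ccccc3)c(OCc3ccccc3)c1)[C@@H](OC(C)=O)[C@@H]2c1c(OCc3ccccc3)cc(OCc3ccccc3)c2c1O[C@H](c1ccc(OCc3ccccc3)c(OCc3ccccc3)c1)[C@@H](OC(C)=O)[CH+]2.[O-]S(=O)(=O)C(F)(F)F | intermediate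
20 | tetra-O-acetyl-hexadeca-O-benzyl catechin-(4α→8)-catechin-(4α→8)-catechin-(4α→8)-catechin (every 3-OH acetylated, every phenol benzylated) | c1(OCc3ccccc3)cc(OCc3ccccc3)c2c(c1)O[C@H](c1ccc(OCc3ccccc3)c(OCc3ccccc3)c1)[C@@H](OC(C)=O)[C@@H]2c1c(OCc3ccccc3)cc(OCc3ccccc3)c2c1O[C@H](c1ccc(OCc3ccccc3)c(OCc3ccccc3)c1)[C@@H](OC(C)=O)[C@@H]2c1c(OCc3ccccc3)cc(OCc3ccccc3)c2c1O[C@H](c1ccc(OCc3ccccc3)c(OCc3ccccc3)c1)[C@@H](OC(C)=O)[C@@H]2c1c(OCc3ccccc3)cc(OCc3ccccc3)c2c1O[C@H](c1ccc(OCc3ccccc3)c(OCc3ccccc3)c1)[C@@H](OC(C)=O)C2 | intermediate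
21 | hexadeca-O-benzyl catechin-(4α→8)-catechin-(4α→8)-catechin-(4α→8)-catechin (four free 3-OH) | c1(OCc3ccccc3)cc(OCc3ccccc3)c2c(c1)O[C@H](c1ccc(OCc3ccccc3)c(OCc3ccccc3)c1)[C@@H](O)[C@@H]2c1c(OCc3ccccc3)cc(OCc3ccccc3)c2c1O[C@H](c1ccc(OCc3ccccc3)c(OCc3ccccc3)c1)[C@@H](O)[C@@H]2c1c(OCc3ccccc3)cc(OCc3ccccc3)c2c1O[C@H](c1ccc(OCc3ccccc3)c(OCc3ccccc3)c1)[C@@H](O)[C@@H]2c1c(OCc3ccccc3)cc(OCc3ccccc3)c2c1O[C@H](c1ccc(OCc3ccccc3)c(OCc3ccccc3)c1)[C@@H](O)C2 | intermediate
22 | catechin-(4α→8)-catechin-(4α→8)-catechin-(4α→8)-catechin, CNP0236700.2 | Oc1cc(O)c2c(c1)O[C@H](c1ccc(O)c(O)c1)[C@@H](O)[C@@H]2c1c(O)cc(O)c2c1O[C@H](c1ccc(O)c(O)c1)[C@@H](O)[C@@H]2c1c(O)cc(O)c2c1O[C@H](c1ccc(O)c(O)c1)[C@@H](O)[C@@H]2c1c(O)cc(O)c2c1O[C@H](c1ccc(O)c(O)c1)[C@@H](O)C2 | target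

**Summary**

Total step count: 16.
Longest linear sequence: 11 steps (steps 1, 2, 3, 6, 10, 11, 12, 13, 14, 15, 16).

Steps most likely to fail:

1. Step 14 (key step). What may go wrong: ionisation of the acyclic benzylic C2–O1 aryl ether before ring closure (loss of the C2 configuration or fragmentation), capture of the cation by the free C6 or C8 position of another molecule (oligomerisation), and insufficient α-facial selectivity at C4. The fallback uses known chemistry, sets out from 17 and returns at 20; it separates the two C–C bond formations. Aldehyde 17 alone is cyclised with Me2AlCl (1.5 equiv, CH2Cl2, −78 °C), a Lewis acid carbonyl–arene hydroxyalkylation in which the product is held as an aluminium alkoxide that cannot ionise. After aqueous work-up this should give the ring-closed 3-O-acetyl flavan-4-ol F1. F1 is then treated as an ordinary flavan-4-ol electrophile and condensed with 6 (3 equiv) under catalytic Me3SiOTf (CH2Cl2, −78 °C), which should give 20.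

2. Step 10. What may go wrong: slow SN2 attack by the phenoxide of 8, which is flanked by the bulky flavan-4-yl group, so that Payne rearrangement, decomposition of the electron-rich epoxide or SN1-type opening without clean inversion take over. The fallback sets out from 7 and 12 and returns at 15; it reverses the order of ether formation and arylation. The unhindered phenol 7 opens epoxide 12 (Cs2CO3 cat., DMF, 60 °C) at the benzylic carbon with inversion to give the diol F2. Selective silylation (TBSCl, Et3N, DMAP) gives the silyl ether F3, and acetylation (Ac2O) in the same flask gives the acetate F4. F4 is then C-alkylated by the cation from 4 (Me3SiOTf cat., CH2Cl2, −78 °C) at a position ortho to the ether oxygen, two equivalent sites against one between the benzyloxy groups. After separation from the regioisomer this gives 15.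

3. Step 6. What may go wrong: poor regioselectivity (attack para to the hydroxyl, between the two benzyloxy groups) and double alkylation of the phenol. The fallback sets out from 4 and returns at 8; it uses commercial phloroglucinol (benzene-1,3,5-triol), whose three ring positions are equivalent. Condensation with 4 (BF3·OEt2, 1,4-dioxane/CH2Cl2, 0 °C) can give only the triol F5. F5 is then benzylated with two equivalents of BnBr (K2CO3, DMF, 0 °C), first at the unhindered para hydroxyl and then at one of the two equivalent hydroxyls flanking the flavanyl group, which should give 8 after chromatography.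

**Further compounds**

F1 | step 14 | 3-O-acetyl-tetra-O-benzylcatechin-(4α→8)-3-O-acetyl-tetra-O-benzyl-4-hydroxycatechin (flavan-4-ol; carbinol drawn 3,4-trans, immaterial) | c1(OCc3ccccc3)cc(OCc3ccccc3)c2c(c1)O[C@H](c1ccc(OCc3ccccc3)c(OCc3ccccc3)c1)[C@@H](OC(C)=O)[C@@H]2c1c(OCc3ccccc3)cc(OCc3ccccc3)c2c1O[C@H](c1ccc(OCc3ccccc3)c(OCc3ccccc3)c1)[C@@H](OC(C)=O)[C@@H]2O
F2 | step 10 | (2S,3R)-3-[3,5-bis(benzyloxy)phenoxy]-3-[3,4-bis(benzyloxy)phenyl]propane-1,2-diol | O(c1cc(OCc2ccccc2)cc(OCc2ccccc2)c1)[C@H](c1ccc(OCc2ccccc2)c(OCc2ccccc2)c1)[C@@H](O)CO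
F3 | step 10 | 1-O-tert-butyldimethylsilyl ether of F2 | O(c1cc(OCc2ccccc2)cc(OCc2ccccc2)c1)[C@H](c1ccc(OCc2ccccc2)c(OCc2ccccc2)c1)[C@@H](O)CO[Si](C)(C)C(C)(C)C
F4 | step 10 | 2-O-acetyl-1-O-tert-butyldimethylsilyl derivative of F2 | O(c1cc(OCc2ccccc2)cc(OCc2ccccc2)c1)[C@H](c1ccc(OCc2ccccc2)c(OCc2ccccc2)c1)[C@@H](OC(C)=O)CO[Si](C)(C)C(C)(C)C
F5 | step 6 | 3-O-acetyl-5,7,3',4'-tetra-O-benzyl-4α-(2,4,6-trihydroxyphenyl)catechin | c1(OCc3ccccc3)cc(OCc3ccccc3)c2c(c1)O[C@H](c1ccc(OCc3ccccc3)c(OCc3ccccc3)c1)[C@@H](OC(C)=O)[C@@H]2c1c(O)cc(O)cc1O
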